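**Plan**

1. Numbering: C1 (methyl bridgehead), C2, C3=C4 (C4 carries formyl C10), C5 (bridgehead, formyl C11), C6 (side chain from C1'), C7, C8, C9 (acetoxy bridge); ring A = C1–C2–C3–C4–C5–C9, ring B = C1–C8–C7–C6–C5–C9.
2. Enabling feature: the 1,4-dialdehyde array C10–C4–C5–C11, whose central C4–C5 bond is both a ring A bond and the last bond to the quaternary bridgehead C5. With the C3=C4 unsaturation removed, cutting it as an oxidative coupling of two enol ethers leaves a monocyclic ring B.
3. Further cuts: C4=C10 and C5=C11 enol ethers back to carbonyls, C9–O, C1–C2 (conjugate addition), C1–CH3 (addition and 1,3-transposition), then C5–C9 and C6–C7 of ring B (aldol, Michael) back to (R)-citronellal and methyl vinyl ketone.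
4. Forward order: ring B (steps 1–4), C1 chain and C9 oxygen (5–7), the two enol ethers (8–9), ring A by anodic C4–C5 coupling (10), then acetate, dialdehyde and ring enal (11–15).
5. Stereochemistry: C1' from (R)-citronellal; C6 from the amine catalyst; C1 by axial cuprate attack cis to the C6 side chain; C9 by hydroxylation on the face opposite the C1 chain and the C6 side chain; C5 dictated by the C1 tether.

Key step: step 10

Assumption: the geometry of the two enol ethers made for the key step and of the later silyl enol ether, and the configuration of the transient C4 centre, have no bearing on the outcome; these compounds would be carried as mixtures and one isomer is drawn.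

**Route**

Step 1
Reactants: 1 (R)-citronellal; 2 methyl vinyl ketone
Product: 3 (2S,3R)-3,7-dimethyl-2-(3-oxobutyl)oct-6-enal
Conditions: (S)-2-[methoxy(diphenyl)methyl]pyrrolidine (5 mol%), ethyl 3,4-dihydroxybenzoate (20 mol%), neat, 4 °C
Reagents that add atoms: none
Why: Enamine-catalysed Michael addition of an aldehyde to a vinyl ketone forms C6–C7; the diarylmethyl group of the (S)-amine blocks one face of the E-enamine, so the acceptor should add to give the (2S) centre (C6) beside the untouched (3R) methyl centre.

Step 2
Reactants: 3 (2S,3R)-3,7-dimethyl-2-(3-oxobutyl)oct-6-enal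
Product: 4 (4S)-4-[(2R)-6-methylhept-5-en-2-yl]cyclohex-2-en-1-one
Conditions: KOH (aq), n-Bu4NOH (cat.), Et2O/THF/H2O, reflux
Reagents that add atoms: none
Why: Intramolecular aldol condensation of the 1,5-keto aldehyde (methyl ketone enolate onto the aldehyde, then dehydration) forms C5–C9 and closes ring B; no stereocentre is formed and cyclisation should outpace epimerisation of C6.

Step 3
Reactants: 4 (4S)-4-[(2R)-6-methylhept-5-en-2-yl]cyclohex-2-en-1-one
Product: 5 (4S)-1-methyl-4-[(2R)-6-methylhept-5-en-2-yl]cyclohex-2-en-1-ol
Conditions: MeLi, Et2O, −78 °C; NH4Cl (aq)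
Reagents that add atoms: methyllithium, [Li]C
Why: 1,2-Addition of a hard organolithium to the enone carbonyl installs the C1 methyl; the new carbinol centre is destroyed in step 4, so both epimers are carried on.

Step 4
Reactants: 5 (4S)-1-methyl-4-[(2R)-6-methylhept-5-en-2-yl]cyclohex-2-en-1-ol
Product: 6 (6S)-3-methyl-6-[(2R)-6-methylhept-5-en-2-yl]cyclohex-2-en-1-one
Conditions: pyridinium chlorochromate [C5H5NH][CrO3Cl], NaOAc, Celite, CH2Cl2, rt
Reagents that add atoms: none
Why: Dauben–Babler oxidative transposition: [3,3] shift of the tertiary allylic chromate ester and oxidation of the resulting secondary chromate move the oxygen from C1 to C5 and make C1 the methyl-bearing β-carbon of a new enone; no stereocentre is formed and the buffer protects C6, which is now α to the carbonyl.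

Step 5
Reactants: 6 (6S)-3-methyl-6-[(2R)-6-methylhept-5-en-2-yl]cyclohex-2-en-1-one; 7 2-(2-bromoethyl)-1,3-dioxolane
Product: 9 ring B trimethylsilyl enol ether, via Grignard reagent 8 (not isolated)
Conditions: 7, Mg, THF, 25 °C; then CuBr·SMe2 (10 mol%), TMSCl, HMPA, THF, −78 °C, add 6; Et3N, cold NaHCO3 (aq)
Reagents that add atoms: chlorotrimethylsilane, C[Si](C)(C)Cl
Why: Copper-catalysed, silyl chloride-accelerated conjugate addition of a Grignard reagent to a β,β-disubstituted enone makes the quaternary C1; antiparallel (axial) attack on the half-chair that keeps the C6 side chain pseudoequatorial should place the new chain cis to that side chain, and O-silylation fixes the enolate as C5=C9.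

Step 6
Reactants: 9 ring B trimethylsilyl enol ether
Product: 11 C9 hydroxy ketone, via lithium enolate 10 (not isolated)
Conditions: MeLi, THF, 0 °C; then −78 °C, 2-(phenylsulfonyl)-3-phenyloxaziridine; NH4Cl (aq)
Reagents that add atoms: 2-(phenylsulfonyl)-3-phenyloxaziridine, O=S(=O)(c1ccccc1)N1OC1c1ccccc1
Why: Regiospecific release of the lithium enolate from the silyl enol ether followed by Davis oxidation (oxygen transfer from an N-sulfonyloxaziridine, inert to the side-chain alkene); the reagent should reach C9 on the ring face that carries neither the C1 chain nor the C6 side chain, giving the hydroxyl cis to the C1 methyl.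

Step 7
Reactants: 11 C9 hydroxy ketone
Product: 12 C9 tert-butyldimethylsilyl ether
Conditions: TBSOTf, 2,6-lutidine, CH2Cl2, −78 → −20 °C
Reagents that add atoms: tert-butyldimethylsilyl triflate, CC(C)(C)[Si](C)(C)OS(=O)(=O)C(F)(F)F
Why: Silylation of a hindered secondary alcohol with a silyl triflate and a hindered pyridine base, run cold so that the dioxolane and the ketone are left alone; no stereocentre changes.

Step 8
Reactants: 12 C9 tert-butyldimethylsilyl ether
Product: 13 silyloxy keto aldehyde
Conditions: pyridinium p-toluenesulfonate (cat.), acetone/H2O 9:1, 55 °C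
Reagents that add atoms: water, O
Why: Mild acid-catalysed hydrolysis (transacetalisation) of the aldehyde dioxolane, much faster than cleavage of the hindered secondary silyl ether and too weakly acidic to hydrate the side-chain alkene or epimerise C6.

Step 9
Reactants: 13 silyloxy keto aldehyde; 14 (methoxymethyl)triphenylphosphonium chloride
Product: 16 ring B bis(methyl enol ether), via phosphorus ylide 15 (not isolated)
Conditions: 14 (5 equiv), KN(SiMe3)2, THF, 0 °C; then 13, 0 → 45 °C
Reagents that add atoms: none
Why: Double Wittig methoxymethylenation: the excess ylide should convert the aldehyde (C4=C10) at once and the hindered C5 ketone (C5=C11) on warming; no stereocentre is formed and the enol ether geometry is immaterial.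

Step 10
Reactants: 16 ring B bis(methyl enol ether)
Product: 17 bicyclo[3.3.1]nonane bis(dimethyl acetal) silyl ether
Conditions: RVC anode, Pt cathode, undivided cell, constant current (2.2 F/mol), 0.1 M LiClO4 in MeOH/THF 1:4, 2,6-lutidine, rt
Reagents that add atoms: methanol, CO
Why: Anodic one-electron oxidation of an enol ether (the more substituted exocyclic one at C5 is expected to go first) gives a radical cation whose C5 terminus is attacked by C4, the nucleophilic β-carbon of the second enol ether; a second electron transfer and methanol capture at C10 and C11 then deliver both acetals, which is the known intramolecular anodic coupling of two enol ethers to 1,4-dicarbonyl bis-acetals, used here to make a quaternary carbon in a bridged ring. Ring A (C1–C2–C3–C4–C5–C9) closes in a 6-exo-trig mode with respect to both C=C bonds. C5 is set by the tether: C4 can reach C5 only on the ring B face that carries the axial C1 chain, through a chair-like 1,3-diaxial bridging transition state, so its configuration follows from C1. C4 is formed without control and is erased in step 15. The step needs the enol ethers to be oxidised in preference to the trisubstituted side-chain alkene and needs cyclisation to outrun methanol capture; the lower oxidation potential of enol ethers under constant current and the short three-carbon tether should secure both, while 2,6-lutidine keeps the medium from hydrolysing the enol ethers.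

Step 11
Reactants: 17 bicyclo[3.3.1]nonane bis(dimethyl acetal) silyl ether
Product: 18 bicyclic C9 alcohol bis(dimethyl acetal)
Conditions: n-Bu4NF, THF, 50 °C
Reagents that add atoms: none
Why: Fluoride-driven cleavage of the silyl ether at the acetal stage, where no aldehyde is present and the β-hydroxy aldehyde retro-aldol pathway is closed; acetals and the alkene are inert.

Step 12
Reactants: 18 bicyclic C9 alcohol bis(dimethyl acetal)
Product: 19 bicyclic C9 acetate bis(dimethyl acetal)
Conditions: Ac2O, 4-(dimethylamino)pyridine, Et3N, CH2Cl2, 40 °C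
Reagents that add atoms: acetic anhydride, CC(=O)OC(C)=O
Why: Acyl-transfer (aminopyridine-catalysed) acetylation of a hindered secondary alcohol; the configuration at C9 is retained because the C–O bond is not touched.

Step 13
Reactants: 19 bicyclic C9 acetate bis(dimethyl acetal)
Product: 20 saturated 1,4-dialdehyde acetate
Conditions: TsOH·H2O (cat.), acetone/H2O 10:1, rt
Reagents that add atoms: water, O
Why: Acid-catalysed hydrolysis of both dimethyl acetals; furan formation from the 1,4-dialdehyde is impossible because C5 bears no hydrogen, the acetate survives, and epimerisation at C4 is of no consequence.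

Step 14
Reactants: 20 saturated 1,4-dialdehyde acetate
Product: 21 C4=C10 trimethylsilyl enol ether
Conditions: TMSOTf, Et3N, CH2Cl2, 0 °C
Reagents that add atoms: trimethylsilyl triflate, C[Si](C)(C)OS(=O)(=O)C(F)(F)F
Why: Soft enolisation and O-silylation of an aldehyde; only the C10 aldehyde has an α-hydrogen (on C4), so the silyl enol ether forms at one site only and C4 ceases to be a stereocentre.

Step 15
Reactants: 21 C4=C10 trimethylsilyl enol ether
Product: 22 target, (1R,5R,6S,9R)-9-acetoxy-1-methyl-6-[(2R)-6-methylhept-5-en-2-yl]bicyclo[3.3.1]non-3-ene-4,5-dicarbaldehyde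
Conditions: Pd(OAc)2 (1.1 equiv), MeCN, rt
Reagents that add atoms: none
Why: Saegusa–Ito oxidation: the silyl enol ether gives a divalent palladium enolate at C4, and β-hydride elimination, which can only involve C3–H because C5 is quaternary, should give the C3=C4 enal without touching the other aldehyde, the acetate or the stereocentres.

**Compound list**

1 | (R)-citronellal | O=CC[C@H](C)CCC=C(C)C | starting material
2 | methyl vinyl ketone | CC(=O)C=C | starting material
3 | (2S,3R)-3,7-dimethyl-2-(3-oxobutyl)oct-6-enal | O=C[C@@H](CCC(C)=O)[C@H](C)CCC=C(C)C | intermediate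
4 | (4S)-4-[(2R)-6-methylhept-5-en-2-yl]cyclohex-2-en-1-one | O=C1C=C[C@H]([C@H](C)CCC=C(C)C)CC1 | intermediate
5 | (4S)-1-methyl-4-[(2R)-6-methylhept-5-en-2-yl]cyclohex-2-en-1-ol, both carbinol epimers | CC1(O)C=C[C@H]([C@H](C)CCC=C(C)C)CC1 | intermediate
6 | (6S)-3-methyl-6-[(2R)-6-methylhept-5-en-2-yl]cyclohex-2-en-1-one | O=C1C=C(C)CC[C@H]1[C@H](C)CCC=C(C)C | intermediate
7 | 2-(2-bromoethyl)-1,3-dioxolane | BrCCC1OCCO1 | starting material
8 | [2-(1,3-dioxolan-2-yl)ethyl]magnesium bromide | Br[Mg]CCC1OCCO1 | intermediate (not isolated)
9 | ring B trimethylsilyl enol ether: C5(OSiMe3)=C9, C1 bearing methyl and a 2-(1,3-dioxolan-2-yl)ethyl chain cis to the C6 side chain | C[Si](C)(C)OC1=C[C@@](C)(CCC2OCCO2)CC[C@H]1[C@H](C)CCC=C(C)C | intermediate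
10 | lithium enolate corresponding to 9 | [Li]OC1=C[C@@](C)(CCC2OCCO2)CC[C@H]1[C@H](C)CCC=C(C)C | intermediate (not isolated)
11 | C9 hydroxy ketone: C5 ketone, C9 hydroxyl cis to the C1 methyl and trans to the C1 chain and the C6 side chain | O=C1[C@H](O)[C@@](C)(CCC2OCCO2)CC[C@H]1[C@H](C)CCC=C(C)C | intermediate
12 | tert-butyldimethylsilyl ether of 11 | O=C1[C@H](O[Si](C)(C)C(C)(C)C)[C@@](C)(CCC2OCCO2)CC[C@H]1[C@H](C)CCC=C(C)C | intermediate
13 | silyloxy keto aldehyde: as 12 with a 3-oxopropyl chain on C1 | O=C1[C@H](O[Si](C)(C)C(C)(C)C)[C@@](C)(CCC=O)CC[C@H]1[C@H](C)CCC=C(C)C | intermediate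
14 | (methoxymethyl)triphenylphosphonium chloride | COC[P+](c1ccccc1)(c1ccccc1)c1ccccc1.[Cl-] | starting material
15 | (methoxymethylidene)triphenylphosphorane | COC=P(c1ccccc1)(c1ccccc1)c1ccccc1 | intermediate (not isolated)
16 | ring B bis(methyl enol ether): C5=C11H(OMe) exocyclic, C1 chain CH2CH2CH=CH(OMe) (C2, C3, C4=C10), C9 silyl ether; mixture of enol ether geometries, the E (chain), Z (ring) isomer drawn | CC(C)(C)[Si](C)(C)O[C@@H]1[C@@](C)(CC/C=C/OC)CC[C@@H]([C@H](C)CCC=C(C)C)/C1=C/OC | intermediate
17 | bicyclo[3.3.1]nonane bis(dimethyl acetal): dimethoxymethyl groups on C4 and C5, C9 silyl ether syn to the C6–C8 bridge; C4 epimers, the one with the C4 acetal equatorial on ring A drawn | CC(C)(C)[Si](C)(C)O[C@@H]1[C@@]2(C)CC[C@H](C(OC)OC)[C@]1(C(OC)OC)[C@H]([C@H](C)CCC=C(C)C)CC2 | intermediate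
18 | C9 alcohol corresponding to 17 | O[C@@H]1[C@@]2(C)CC[C@H](C(OC)OC)[C@]1(C(OC)OC)[C@H]([C@H](C)CCC=C(C)C)CC2 | intermediate
19 | C9 acetate corresponding to 18 | CC(=O)O[C@@H]1[C@@]2(C)CC[C@H](C(OC)OC)[C@]1(C(OC)OC)[C@H]([C@H](C)CCC=C(C)C)CC2 | intermediate
20 | saturated 4,5-dicarbaldehyde with C9 acetate (C4 epimers) | CC(=O)O[C@@H]1[C@@]2(C)CC[C@H](C=O)[C@]1(C=O)[C@H]([C@H](C)CCC=C(C)C)CC2 | intermediate
21 | trimethylsilyl enol ether of the C10 aldehyde (C4=C10H–OSiMe3), C11 aldehyde free | CC(=O)O[C@@H]1[C@@]2(C)CCC(=CO[Si](C)(C)C)[C@]1(C=O)[C@H]([C@H](C)CCC=C(C)C)CC2 | intermediate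
22 | (1R,5R,6S,9R)-9-acetoxy-1-methyl-6-[(2R)-6-methylhept-5-en-2-yl]bicyclo[3.3.1]non-3-ene-4,5-dicarbaldehyde | CC(=O)O[C@@H]1[C@@]2(C)CC=C(C=O)[C@]1(C=O)[C@H]([C@H](C)CCC=C(C)C)CC2 | target

**Step count and risks**

Total step count: 15. Longest linear sequence: 15 steps (steps 1–15 from (R)-citronellal; compounds 2, 7 and 14 are commercial).

Steps most likely to fail:

1. Step 10. Methanol capture of the radical cation, or further oxidation, may outrun C4–C5 bond formation at the crowded, tetrasubstituted C5, so that open-chain acetals form in place of ring A. The fallback leaves the anode and the protic medium. Setting out from 16, brief treatment with aqueous oxalic acid in THF hydrolyses both enol ethers to the ring B dialdehyde F1 (4-oxobutyl chain on C1, formyl on C5). TBSOTf and Et3N convert both aldehydes into the bis(silyl enol ether) F2. Oxidation with (NH4)2Ce(NO3)6 (tetravalent cerium) and NaHCO3 in MeCN at −10 °C, an intramolecular oxidative coupling of two enol silanes, closes C4–C5 in a non-nucleophilic solvent, where loss of the silyl groups rather than solvent capture ends the reaction; this gives the bicyclic silyloxy dialdehyde F3. HF·pyridine in THF frees the C9 alcohol as the hydroxy dialdehyde F4 under acidic conditions that avoid retro-aldol cleavage, and Ac2O in pyridine returns to the route at 20.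

2. Step 9. The ylide may act as a base on the hindered α-silyloxy ketone, leading to enolisation with epimerisation at C6 or to no addition at C5, while only the aldehyde is olefinated. The fallback olefinates the two carbonyls separately and uses a smaller, more nucleophilic carbanion for the ketone. From 13, 1.1 equivalents of ylide 15 at −78 °C should convert only the aldehyde and give the keto enol ether F5. Methoxy(trimethylsilyl)methyllithium (from MeOCH2SiMe3 and s-BuLi, THF, −78 °C, with anhydrous CeCl3 if enolisation intervenes) adds to the C5 ketone to give the β-hydroxysilane F6. KH in THF then effects Peterson elimination and returns to the route at 16.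

3. Step 5. Facial selectivity at C1 may be poor, because the only control element is the conformational preference of the distant C6 side chain. The fallback takes facial control away from the substrate. From 6, Grignard reagent 8 is added under catalysis by Cu(OTf)2 and an enantiopure N-heterocyclic carbene ligand (generated from its imidazolinium salt by the Grignard reagent), the catalytic enantioselective conjugate addition known to build quaternary centres on 3-methylcyclohex-2-enones. Both ligand enantiomers would be tried and the one matched with the intrinsic axial preference kept. The magnesium enolate is silylated with TMSCl and Et3N to return directly to 9, so no compound outside the list arises (entry F0).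

**Further compounds**

F1 | step 10 | ring B dialdehyde: C9 silyl ether, 4-oxobutyl chain on C1, formyl on C5 (C5 epimers) | CC(C)(C)[Si](C)(C)O[C@@H]1[C@@](C)(CCCC=O)CC[C@@H]([C@H](C)CCC=C(C)C)C1C=O
F2 | step 10 | bis(tert-butyldimethylsilyl enol ether) of F1 | CC(C)(C)[Si](C)(C)O[C@@H]1[C@@](C)(CCC=CO[Si](C)(C)C(C)(C)C)CC[C@@H]([C@H](C)CCC=C(C)C)C1=CO[Si](C)(C)C(C)(C)C
F3 | step 10 | bicyclic 4,5-dicarbaldehyde with C9 silyl ether (C4 epimers) | CC(C)(C)[Si](C)(C)O[C@@H]1[C@@]2(C)CC[C@H](C=O)[C@]1(C=O)[C@H]([C@H](C)CCC=C(C)C)CC2
F4 | step 10 | bicyclic 9-hydroxy-4,5-dicarbaldehyde (C4 epimers) | O[C@@H]1[C@@]2(C)CC[C@H](C=O)[C@]1(C=O)[C@H]([C@H](C)CCC=C(C)C)CC2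
F5 | step 9 | keto enol ether: as 13 with the chain aldehyde converted to CH=CH(OMe) | O=C1[C@H](O[Si](C)(C)C(C)(C)C)[C@@](C)(CCC=COC)CC[C@H]1[C@H](C)CCC=C(C)C
F6 | step 9 | β-hydroxysilane: C5 tertiary alcohol bearing CH(OMe)SiMe3 (diastereomer mixture at both new centres) | CC(C)(C)[Si](C)(C)O[C@@H]1[C@@](C)(CCC=COC)CC[C@@H]([C@H](C)CCC=C(C)C)C1(O)C(OC)[Si](C)(C)C
F0 | step 5 | none | none
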